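**Plan**

1. Retrosynthesis: the 1,2-dioxolane is opened at C4–C5 and at O2–C3 in one cut. This gives a three-atom cation C5(+)–O1–O2–SiEt3 (a peroxycarbenium ion) and the two-carbon partner C4=C3, methyl 3-methylbut-3-enoate.
2. Enabling feature: ring C5 is a ketone-level carbon (bonded to O1, CH3, C4 and the side-chain CH2), and ring C3 is fully substituted next to the unsubstituted C4H2. The ring is therefore the formal [3+2] adduct of a ketone-derived peroxycarbenium ion and a 1,1-disubstituted alkene whose Markovnikov cation is tertiary.
3. The ion precursor, a methoxy triethylsilylperoxy ketal, goes back to a 2-methyl-1-alkene (ozonolysis in MeOH), then to a methyl ketone (Wittig), then to (R)-citronellic acid and 4-phenyl-1-butene (MeLi, cross-metathesis, hydrogenation).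
4. Forward order: side chain first (steps 1–3), peroxyketal next (steps 4–6), the only ring last (step 7).
5. Stereochemistry: the side-chain centre comes unchanged from (R)-citronellic acid. The two quaternary ring centres C3 and C5 are both created in step 7 under control of a confined chiral counteranion.

Key step: step 7

Assumption: the sense of induction of the chiral anion cannot be predicted with confidence, so the catalyst antipode that gives the (3R,5S) ring is to be fixed by experiment; commercial (R)-citronellic acid is taken in its highest available enantiomeric purity.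

**Route**

Step 1
Reactants: 1 (3R)-3,7-dimethyloct-6-enoic acid [(R)-citronellic acid]
Product: 3 (4R)-4,8-dimethylnon-7-en-2-one, via dilithium gem-diolate 2 (not isolated)
Conditions: MeLi (2.2 equiv), Et2O, 0 °C to rt; inverse quench into cold 1 M HCl
Reagents that add atoms: methyllithium, C[Li]
Why: Addition of methyllithium to the lithium carboxylate (organolithium–carboxylate ketone synthesis) should stop at the dilithium gem-diolate 2, which gives the methyl ketone only on acidic work-up; the stereocentre is β to the new carbonyl and cannot epimerise, and no new stereocentre forms.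

Step 2
Reactants: 3 (4R)-4,8-dimethylnon-7-en-2-one; 4 but-3-en-1-ylbenzene (4-phenyl-1-butene)
Product: 5 (4R)-4-methyl-10-phenyldec-7-en-2-one
Conditions: 4 (3 equiv), second-generation Grubbs catalyst RuCl2(=CHPh)(PCy3)(H2IMes) (5 mol%), CH2Cl2, 40 °C, N2 sweep
Reagents that add atoms: none
Why: Olefin cross-metathesis should exchange the isopropylidene terminus of 3 for the terminal alkene of 4 with loss of volatile 2-methylpropene; the ketone is inert to the ruthenium carbene, and the E/Z mixture expected is irrelevant because the alkene is hydrogenated next.

Step 3
Reactants: 5 (4R)-4-methyl-10-phenyldec-7-en-2-one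
Product: 6 (4R)-4-methyl-10-phenyldecan-2-one
Conditions: H2 (1 atm), 10% Pd/C, EtOAc, rt
Reagents that add atoms: none
Why: Heterogeneous catalytic hydrogenation should saturate the disubstituted alkene while the ketone and the benzene ring stay intact under these mild conditions; no stereocentre is formed or touched.

Step 4
Reactants: 6 (4R)-4-methyl-10-phenyldecan-2-one
Product: 7 (4R)-2,4-dimethyl-10-phenyldec-1-ene
Conditions: Ph3PCH3Br, KOtBu, THF, 0 °C to rt
Reagents that add atoms: methyltriphenylphosphonium bromide, C[P+](c1ccccc1)(c1ccccc1)c1ccccc1.[Br-]
Why: Wittig methylenation of the methyl ketone should give the 1,1-disubstituted alkene; the only stereocentre is β to the carbonyl, so the basic ylide cannot epimerise it.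

Step 5
Reactants: 7 (4R)-2,4-dimethyl-10-phenyldec-1-ene
Product: 9 (2RS,4R)-2-hydroperoxy-2-methoxy-4-methyl-10-phenyldecane, via carbonyl oxide 8 (not isolated)
Conditions: O3/O2, CH2Cl2–MeOH (4:1), NaHCO3, −78 °C, Sudan Red 7B end point; N2 purge, cold concentration, no reductive work-up
Reagents that add atoms: ozone, [O-][O+]=O; methanol, CO
Why: Ozonolysis of a 1,1-disubstituted alkene in methanol should cleave the primary ozonide preferentially to the more substituted carbonyl oxide 8 and formaldehyde, and methanol traps 8 as the α-methoxy hydroperoxide; the new acetal carbon forms as a mixture of epimers, which does not matter because it becomes planar in step 7, and the benzene ring reacts far more slowly with ozone than the alkene when ozone is dosed to the indicator end point.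

Step 6
Reactants: 9 (2RS,4R)-2-hydroperoxy-2-methoxy-4-methyl-10-phenyldecane
Product: 10 triethyl{[(2RS,4R)-2-methoxy-4-methyl-10-phenyldecan-2-yl]peroxy}silane
Conditions: Et3SiCl, imidazole, DMF, 0 °C
Reagents that add atoms: chlorotriethylsilane, CC[Si](Cl)(CC)CC
Why: O-Silylation of the hydroperoxide under buffered, non-acidic conditions should leave the acid-labile peroxyketal intact; the silyl group later serves as the leaving group on oxygen in the ring closure.

Step 7
Reactants: 10 triethyl{[(2RS,4R)-2-methoxy-4-methyl-10-phenyldecan-2-yl]peroxy}silane; 11 methyl 3-methylbut-3-enoate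
Product: 14 methyl 2-[(3R,5S)-3,5-dimethyl-5-[(2R)-2-methyl-8-phenyloctyl]-1,2-dioxolan-3-yl]acetate, via peroxycarbenium ion 12 (not isolated), via tertiary carbenium ion 13 (not isolated)
Conditions: 11 (3 equiv), [(3,3'-Ar2-1,1'-binaphthalene-2,2'-diyl)O2P(=NSO2CF3)]2NH (Ar = 3,5-(CF3)2C6H3; 5 mol%, antipode giving the (3R,5S) ring), 4 Å molecular sieves, toluene, −78 °C; Et3N quench at −78 °C
Reagents that add atoms: none
Why: Proposed new method: the strong chiral acid (after the first turnover its Et3Si derivative) should remove the methoxy group of 10 as Et3SiOMe and leave peroxycarbenium ion 12 as a contact ion pair with the confined imidodiphosphorimidate anion; the CH2 terminus of 11 then attacks the carbenium carbon to form the C4–C5 bond and tertiary carbenium ion 13, whose cationic C3 is captured by the silylated distal peroxide oxygen with return of Et3Si+ to the anion, which closes the catalytic cycle. The closest known reaction type is the SnCl4-promoted [3+2] annulation of triethylsilyl peroxyketals with 1,1-disubstituted alkenes, which gives 3,3,5,5-tetrasubstituted 1,2-dioxolanes without absolute stereocontrol; the chiral-anion control is new, and its mechanistic models are additions of weak π-nucleophiles to ketone-derived silyloxocarbenium ions and asymmetric intermolecular Prins reactions of alkenes under the same anion class. The only ring, the 1,2-dioxolane, closes by O2–C3 bond formation as a cation–nucleophile collapse (five-membered, formally 5-endo with respect to the consumed C4=C3 bond, unproblematic because a free planar carbenium centre is attacked), the whole being a stepwise polar [3+2]. C5 is set in the C–C bond-forming step by the anion, which must tell the CH3 flank of 12 from the CH2CH(CH3)(CH2)6Ph flank (the side-chain stereocentre is 1,3-remote and offers no useful induction, so this is catalyst control alone); C3 is set in the ring closure inside the same ion pair, where placing CH2CO2Me anti to the long C5 substituent gives the required 3,5-trans-dimethyl arrangement. The step needs Markovnikov attack, ionisation of OMe and not of OOSiEt3, and O-capture faster than proton loss from 13; the 1,1-disubstitution of 11 (only one tertiary cation possible), the higher basicity and accessibility of the methoxy oxygen compared with the silylated peroxide oxygen, and the five-membered intramolecular trap at −78 °C are expected to secure them. Minor ring isomers are diastereomers of 14 because of the fixed side-chain centre and should be removable by chromatography.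

**Compound list**

1 | (3R)-3,7-dimethyloct-6-enoic acid [(R)-citronellic acid] | OC(=O)C[C@H](C)CCC=C(C)C | starting material
2 | dilithium (4R)-4,8-dimethylnon-7-ene-2,2-diolate | CC(O[Li])(O[Li])C[C@H](C)CCC=C(C)C | intermediate
3 | (4R)-4,8-dimethylnon-7-en-2-one | CC(=O)C[C@H](C)CCC=C(C)C | intermediate
4 | but-3-en-1-ylbenzene (4-phenyl-1-butene) | C=CCCc1ccccc1 | starting material
5 | (4R)-4-methyl-10-phenyldec-7-en-2-one (E/Z mixture expected, E drawn) | CC(=O)C[C@H](C)CC/C=C/CCc1ccccc1 | intermediate
6 | (4R)-4-methyl-10-phenyldecan-2-one | CC(=O)C[C@H](C)CCCCCCc1ccccc1 | intermediate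
7 | (4R)-2,4-dimethyl-10-phenyldec-1-ene | C=C(C)C[C@H](C)CCCCCCc1ccccc1 | intermediate
8 | (4R)-4-methyl-10-phenyldecan-2-one O-oxide (carbonyl oxide) | CC(=[O+][O-])C[C@H](C)CCCCCCc1ccccc1 | intermediate
9 | (2RS,4R)-2-hydroperoxy-2-methoxy-4-methyl-10-phenyldecane (both C2 epimers) | COC(C)(OO)C[C@H](C)CCCCCCc1ccccc1 | intermediate
10 | triethyl{[(2RS,4R)-2-methoxy-4-methyl-10-phenyldecan-2-yl]peroxy}silane (both C2 epimers) | COC(C)(OO[Si](CC)(CC)CC)C[C@H](C)CCCCCCc1ccccc1 | intermediate
11 | methyl 3-methylbut-3-enoate | COC(=O)CC(C)=C | starting material
12 | peroxycarbenium ion, [(4R)-4-methyl-10-phenyldecan-2-ylidene](triethylsilyloxy)oxonium | CC(=[O+]O[Si](CC)(CC)CC)C[C@H](C)CCCCCCc1ccccc1 | intermediate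
13 | tertiary carbenium ion, the C–C adduct of 12 and 11 (cation at the future C3, the future C5 configured as in 14) | COC(=O)C[C+](C)C[C@](C)(C[C@H](C)CCCCCCc1ccccc1)OO[Si](CC)(CC)CC | intermediate
14 | methyl 2-[(3R,5S)-3,5-dimethyl-5-[(2R)-2-methyl-8-phenyloctyl]-1,2-dioxolan-3-yl]acetate | COC(=O)C[C@@]1(C)C[C@](C)(C[C@H](C)CCCCCCc2ccccc2)OO1 | target

**Totals and risks**

Total step count: 7. Longest linear sequence: 7 steps (1 to 14).

Steps most likely to fail:

1. Step 7 (bears the label). What may go wrong: ionisation of the silylperoxy group in place of the methoxy group, insufficient facial discrimination at the peroxycarbenium carbon or in the ring closure, and proton loss from the tertiary cation in place of O-capture. The fallback sets out from 10 and comes back at 14, by known chemistry in which the two bonds are made one after the other. Methyl 3-methylbut-2-enoate is converted (LiN(iPr)2, Me3SiCl, THF, −78 °C) into the silyl dienolate [(1-methoxy-3-methylbuta-1,3-dien-1-yl)oxy]trimethylsilane F1. SnCl4 (CH2Cl2, −78 °C) ionises 10 to the same peroxycarbenium ion, which the much more nucleophilic γ-carbon of F1 should trap in a vinylogous Mukaiyama-type addition to give the enoate methyl (2E,7R)-3,5,7-trimethyl-13-phenyl-5-[(triethylsilyl)peroxy]tridec-2-enoate F2. HF·pyridine (THF, 0 °C) frees the hydroperoxide methyl (2E,7R)-5-hydroperoxy-3,5,7-trimethyl-13-phenyltridec-2-enoate F3, and Et2NH in CF3CH2OH closes the ring by 5-exo-trig conjugate addition of the hydroperoxide to give 14. This sequence has no absolute control at C3 and C5, so 14 would be taken from its ring isomers by preparative HPLC; that is possible in principle because the fixed side-chain centre makes all of them diastereomers.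

2. Step 5. What may go wrong: cleavage of the primary ozonide in the wrong sense (back to ketone 6, which can be recycled through step 4), over-oxidation of the arene, and acid-induced rearrangement of the hydroperoxyketal during isolation. The fallback sets out from 6 and comes back at 9, bypassing steps 4 and 5. Ketone 6 is converted with HC(OMe)3 in MeOH (catalytic p-toluenesulfonic acid monohydrate, rt) into the dimethyl ketal [(7R)-9,9-dimethoxy-7-methyldecyl]benzene F4. Acid-catalysed exchange of one methoxy group with anhydrous ethereal H2O2 (one equivalent, catalytic camphorsulfonic acid, 0 °C) should then give 9.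

3. Step 2. What may go wrong: slow turnover at the trisubstituted alkene, competing self-metathesis of the terminal alkene, and double-bond migration. The fallback sets out from 3 and comes back at 5. Ozonolysis of the trisubstituted alkene of 3 (O3, CH2Cl2, −78 °C; Me2S) should give the keto aldehyde (4R)-4-methyl-6-oxoheptanal F5. The aldehyde is then olefinated chemoselectively in the presence of the methyl ketone with the ylide made from (3-phenylpropyl)triphenylphosphonium bromide and NaN(SiMe3)2 (THF, −78 °C), which should give 5 enriched in the Z isomer; the geometry is irrelevant before hydrogenation.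

**Further compounds**

F1 | step 7 | [(1-methoxy-3-methylbuta-1,3-dien-1-yl)oxy]trimethylsilane | COC(O[Si](C)(C)C)=CC(C)=C
F2 | step 7 | methyl (2E,7R)-3,5,7-trimethyl-13-phenyl-5-[(triethylsilyl)peroxy]tridec-2-enoate (both C5 epimers) | COC(=O)/C=C(\C)CC(C)(OO[Si](CC)(CC)CC)C[C@H](C)CCCCCCc1ccccc1
F3 | step 7 | methyl (2E,7R)-5-hydroperoxy-3,5,7-trimethyl-13-phenyltridec-2-enoate (both C5 epimers) | COC(=O)/C=C(\C)CC(C)(OO)C[C@H](C)CCCCCCc1ccccc1
F4 | step 5 | [(7R)-9,9-dimethoxy-7-methyldecyl]benzene | COC(C)(OC)C[C@H](C)CCCCCCc1ccccc1
F5 | step 2 | (4R)-4-methyl-6-oxoheptanal | CC(=O)C[C@H](C)CCC=O
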